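**Assumption:** (S)-(−)-α-ionone of high ee is taken as a purchasable speciality chemical (availability not verified); locants in the text use carotenoid numbering (ring C1–C6, chain C7–C15, primes for the ring B half).

**Structure check.** The target is the all-E C40 nonaene with two 5-hydroxy-3-oxo-5,6-dihydro end groups. Both C6 centres are S, but the ends are C5 epimers: ring A is (5S,6S) with 5-OH trans to the chain, ring B is (5'R,6'S) with 5-OH cis to the chain. The route therefore assembles two different C15 halves stepwise.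

## Retrosynthetic overview

1. Target 21 ⇒ oxidation of the two secondary C3/C3' carbinols of the all-E C40 tetrol 20; the C3 hydroxyls are stereochemical relay groups.
2. 20 ⇒ two Wittig disconnections (C11=C12 and C11'=C12'): ring A C15 phosphonium salt 10 + C10 dialdehyde 14 + ring B C15 phosphonium salt 13.
3. 10 and 13 ⇒ triols ⇒ syn-epoxy alcohols (LiAlH4 opens the epoxide at C4 and reduces the ester) ⇒ the two C3-epimeric allylic alcohols 6 and 7 (OH-directed epoxidation sets C5).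
4. 6 and 7 ⇒ one enone ester 5 (Luche reduction) ⇒ allylic oxidation and Horner–Wadsworth–Emmons olefination from (S)-α-ionone 1, which supplies C6 (S) of both halves.
5. No carbocycle is built: both six-membered rings come intact from 1. The ring A half is finished in steps 4–6 and the ring B half in steps 7–9; only transient oxiranes are made (steps 4, 7) and opened (steps 5, 8).

## Route

**Step 1**
Reactants: 1 (S)-α-ionone; 2 triethyl phosphonoacetate
Product: 4 ethyl (2E,4E)-3-methyl-5-[(1S)-2,6,6-trimethylcyclohex-2-en-1-yl]penta-2,4-dienoate, via sodium phosphonate carbanion 3 (not isolated)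
Conditions: NaH, THF, 0 → 40 °C; chromatography (removes minor 2Z isomer)
Reagents that add atoms: none
Why: Horner–Wadsworth–Emmons olefination of the methyl ketone by the stabilised phosphonate carbanion gives mainly the 2E dienoate (about 4:1), and this weakly basic carbanion leaves the C6 stereocentre of 1 untouched.

**Step 2**
Reactants: 4 ethyl (2E,4E)-3-methyl-5-[(1S)-2,6,6-trimethylcyclohex-2-en-1-yl]penta-2,4-dienoate
Product: 5 ethyl (2E,4E)-3-methyl-5-[(1S)-2,6,6-trimethyl-4-oxocyclohex-2-en-1-yl]penta-2,4-dienoate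
Conditions: t-BuOOH (70 % aq., 5 equiv), Rh2(cap)4 (1 mol %, cap = caprolactamate), K2CO3 (0.5 equiv), CH2Cl2, rt
Reagents that add atoms: tert-butyl hydroperoxide, CC(C)(C)OO
Why: Catalysed radical allylic C–H oxidation (Kharasch-type peroxyl radical chain) converts the only ring CH2 next to the trisubstituted alkene (C3) into the enone carbonyl, while the tertiary C6–H, buried between the gem-dimethyl carbon and the side chain, is spared so C6 stays S.

**Step 3**
Reactants: 5 ethyl (2E,4E)-3-methyl-5-[(1S)-2,6,6-trimethyl-4-oxocyclohex-2-en-1-yl]penta-2,4-dienoate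
Product: 6 ethyl (2E,4E)-5-[(1S,4S)-4-hydroxy-2,6,6-trimethylcyclohex-2-en-1-yl]-3-methylpenta-2,4-dienoate (3-OH trans to the side chain) and 7 ethyl (2E,4E)-5-[(1S,4R)-4-hydroxy-2,6,6-trimethylcyclohex-2-en-1-yl]-3-methylpenta-2,4-dienoate (3-OH cis to the side chain); both isolated by chromatography
Conditions: NaBH4, CeCl3·7H2O, MeOH, −20 °C
Reagents that add atoms: none
Why: Luche reduction adds hydride 1,2 to the enone carbonyl without touching the dienoate, and because the remote C6 substituent gives little facial bias both C3 epimers form and both are used, each later steering oxygen to one face of C4=C5 and so to one of the two C5 configurations of the target.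

**Step 4**
Reactants: 6 ethyl (2E,4E)-5-[(1S,4S)-4-hydroxy-2,6,6-trimethylcyclohex-2-en-1-yl]-3-methylpenta-2,4-dienoate
Product: 8 ethyl (2E,4E)-5-[(1R,2S,5S,6S)-5-hydroxy-1,3,3-trimethyl-7-oxabicyclo[4.1.0]heptan-2-yl]-3-methylpenta-2,4-dienoate (epoxide and OH on the face opposite the side chain)
Conditions: VO(acac)2 (3 mol %), t-BuOOH (1.5 equiv, decane), CH2Cl2, 0 °C → rt
Reagents that add atoms: tert-butyl hydroperoxide, CC(C)(C)OO
Why: Hydroxyl-directed epoxidation (Sharpless vanadium/t-BuOOH system) delivers oxygen to the C4=C5 face that carries the C3–OH, here the face opposite the side chain, which fixes the C5–O bond trans to the chain (future 5S) and leaves the electron-poor dienoate alone.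

**Step 5**
Reactants: 8 ethyl (2E,4E)-5-[(1R,2S,5S,6S)-5-hydroxy-1,3,3-trimethyl-7-oxabicyclo[4.1.0]heptan-2-yl]-3-methylpenta-2,4-dienoate
Product: 9 (2E,4E)-5-[(1S,2S,4S)-2,4-dihydroxy-2,6,6-trimethylcyclohexyl]-3-methylpenta-2,4-dien-1-ol
Conditions: LiAlH4 (excess), THF, 0 → 40 °C; aq. NaOH work-up
Reagents that add atoms: none
Why: Hydride opens the trisubstituted epoxide by SN2 attack at the less substituted C4 (the classical 4,5-epoxy-3-ol to 3,5-diol reduction), so the C5–O bond and its configuration survive as the tertiary alcohol, and the same reagent reduces the ester 1,2 to the primary allylic alcohol.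

**Step 6**
Reactants: 9 (2E,4E)-5-[(1S,2S,4S)-2,4-dihydroxy-2,6,6-trimethylcyclohexyl]-3-methylpenta-2,4-dien-1-ol
Product: 10 [(2E,4E)-5-[(1S,2S,4S)-2,4-dihydroxy-2,6,6-trimethylcyclohexyl]-3-methylpenta-2,4-dien-1-yl]triphenylphosphonium bromide
Conditions: PPh3·HBr, MeOH, 0 °C → rt
Reagents that add atoms: triphenylphosphine hydrobromide, [Br-].[PH+](c1ccccc1)(c1ccccc1)c1ccccc1
Why: Phosphonium salt formation by SN1 substitution (pentadienyl cation trapped by PPh3 at the unhindered primary terminus) engages only the dienylic primary alcohol, since the secondary and the non-allylic tertiary hydroxyls do not ionise, and no stereocentre is touched.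

**Step 7**
Reactants: 7 ethyl (2E,4E)-5-[(1S,4R)-4-hydroxy-2,6,6-trimethylcyclohex-2-en-1-yl]-3-methylpenta-2,4-dienoate
Product: 11 ethyl (2E,4E)-5-[(1S,2S,5R,6R)-5-hydroxy-1,3,3-trimethyl-7-oxabicyclo[4.1.0]heptan-2-yl]-3-methylpenta-2,4-dienoate (epoxide, OH and side chain all on one face)
Conditions: VO(acac)2 (5 mol %), t-BuOOH (1.5 equiv, decane), CH2Cl2, 0 °C → rt
Reagents that add atoms: tert-butyl hydroperoxide, CC(C)(C)OO
Why: The same hydroxyl-directed epoxidation, now run on the C3 epimer, places the oxirane on the face of the C3–OH and of the side chain (reactive conformer: OH pseudoaxial, chain pseudoequatorial), which fixes the C5–O bond cis to the chain (future 5'R).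

**Step 8**
Reactants: 11 ethyl (2E,4E)-5-[(1S,2S,5R,6R)-5-hydroxy-1,3,3-trimethyl-7-oxabicyclo[4.1.0]heptan-2-yl]-3-methylpenta-2,4-dienoate
Product: 12 (2E,4E)-5-[(1S,2R,4R)-2,4-dihydroxy-2,6,6-trimethylcyclohexyl]-3-methylpenta-2,4-dien-1-ol
Conditions: LiAlH4 (excess), THF, 0 → 40 °C; aq. NaOH work-up
Reagents that add atoms: none
Why: As in step 5, SN2 hydride opening at C4 leaves the C5–O bond and configuration intact as the tertiary alcohol, and the ester is reduced 1,2 to the primary allylic alcohol.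

**Step 9**
Reactants: 12 (2E,4E)-5-[(1S,2R,4R)-2,4-dihydroxy-2,6,6-trimethylcyclohexyl]-3-methylpenta-2,4-dien-1-ol
Product: 13 [(2E,4E)-5-[(1S,2R,4R)-2,4-dihydroxy-2,6,6-trimethylcyclohexyl]-3-methylpenta-2,4-dien-1-yl]triphenylphosphonium bromide
Conditions: PPh3·HBr, MeOH, 0 °C → rt
Reagents that add atoms: triphenylphosphine hydrobromide, [Br-].[PH+](c1ccccc1)(c1ccccc1)c1ccccc1
Why: SN1 phosphonium salt formation at the dienylic primary alcohol only, as in step 6, with all stereocentres untouched.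

**Step 10**
Reactants: 10 [(2E,4E)-5-[(1S,2S,4S)-2,4-dihydroxy-2,6,6-trimethylcyclohexyl]-3-methylpenta-2,4-dien-1-yl]triphenylphosphonium bromide; 14 (2E,4E,6E)-2,7-dimethylocta-2,4,6-trienedial
Product: 17 (2E,4E,6E,8E,10E,12E)-13-[(1S,2S,4S)-2,4-dihydroxy-2,6,6-trimethylcyclohexyl]-2,7,11-trimethyltrideca-2,4,6,8,10,12-hexaenal, via ring A ylide 15 (not isolated), via 8Z aldehyde 16 (not isolated)
Conditions: 14 (3 equiv), NaOMe (1.05 equiv, slow addition), MeOH/CH2Cl2, −10 °C → rt; then heptane/EtOH, reflux, N2, dark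
Reagents that add atoms: none
Why: Wittig olefination of the semi-stabilised allylic ylide with one formyl group of the dialdehyde, used in threefold excess for statistical mono-condensation, forms C11=C12, and the hindered Z isomer formed alongside relaxes thermally to all-E.

**Step 11**
Reactants: 13 [(2E,4E)-5-[(1S,2R,4R)-2,4-dihydroxy-2,6,6-trimethylcyclohexyl]-3-methylpenta-2,4-dien-1-yl]triphenylphosphonium bromide; 17 (2E,4E,6E,8E,10E,12E)-13-[(1S,2S,4S)-2,4-dihydroxy-2,6,6-trimethylcyclohexyl]-2,7,11-trimethyltrideca-2,4,6,8,10,12-hexaenal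
Product: 20 all-E (3S,5S,6S,3'R,5'R,6'S)-5,6,5',6'-tetrahydro-β,β-carotene-3,5,3',5'-tetrol, via ring B ylide 18 (not isolated), via 11'Z tetrol 19 (not isolated)
Conditions: 13 (1.3 equiv), NaOMe, MeOH/CH2Cl2, 0 °C → rt; then heptane/EtOH, reflux, N2, dark
Reagents that add atoms: none
Why: The second Wittig olefination joins the ring B half to the C25 aldehyde at C11'=C12', completing the C40 nonaene with the two C5-epimeric ends in defined positions, and thermal equilibration again converts the hindered Z isomer into all-E.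

**Step 12**
Reactants: 20 all-E (3S,5S,6S,3'R,5'R,6'S)-5,6,5',6'-tetrahydro-β,β-carotene-3,5,3',5'-tetrol
Product: 21 all-E (5S,6S,5'R,6'S)-5,5'-dihydroxy-5,6,5',6'-tetrahydro-β,β-carotene-3,3'-dione (CNP0366900.1)
Conditions: Dess–Martin periodinane (3 equiv), pyridine, CH2Cl2, 0 °C → rt, dark, Ar
Reagents that add atoms: none
Why: Dess–Martin oxidation turns the two secondary carbinols (C3, C3') into ketones, while the tertiary C5/C5' alcohols cannot be oxidised and the buffered medium avoids dehydration of the new β-hydroxy ketones and leaves the polyene and the C5/C6 centres unchanged.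

## Compound list

1 | (S)-α-ionone, (3E)-4-[(1S)-2,6,6-trimethylcyclohex-2-en-1-yl]but-3-en-2-one | CC(=O)/C=C/[C@H]1C(C)(C)CCC=C1C | starting material
2 | triethyl phosphonoacetate | CCOC(=O)CP(=O)(OCC)OCC | starting material
3 | sodium salt of the triethyl phosphonoacetate carbanion | [Na+].CCOC(=O)[CH-]P(=O)(OCC)OCC | intermediate
4 | ethyl (2E,4E)-3-methyl-5-[(1S)-2,6,6-trimethylcyclohex-2-en-1-yl]penta-2,4-dienoate | CCOC(=O)/C=C(C)/C=C/[C@H]1C(C)(C)CCC=C1C | intermediate
5 | ethyl (2E,4E)-3-methyl-5-[(1S)-2,6,6-trimethyl-4-oxocyclohex-2-en-1-yl]penta-2,4-dienoate | CCOC(=O)/C=C(C)/C=C/[C@H]1C(C)(C)CC(=O)C=C1C | intermediate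
6 | ethyl (2E,4E)-5-[(1S,4S)-4-hydroxy-2,6,6-trimethylcyclohex-2-en-1-yl]-3-methylpenta-2,4-dienoate (OH trans to side chain) | CCOC(=O)/C=C(C)/C=C/[C@H]1C(C)(C)C[C@H](O)C=C1C | intermediate
7 | ethyl (2E,4E)-5-[(1S,4R)-4-hydroxy-2,6,6-trimethylcyclohex-2-en-1-yl]-3-methylpenta-2,4-dienoate (OH cis to side chain) | CCOC(=O)/C=C(C)/C=C/[C@H]1C(C)(C)C[C@@H](O)C=C1C | intermediate
8 | ethyl (2E,4E)-5-[(1R,2S,5S,6S)-5-hydroxy-1,3,3-trimethyl-7-oxabicyclo[4.1.0]heptan-2-yl]-3-methylpenta-2,4-dienoate | CCOC(=O)/C=C(C)/C=C/[C@H]1C(C)(C)C[C@H](O)[C@@H]2O[C@]12C | intermediate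
9 | (2E,4E)-5-[(1S,2S,4S)-2,4-dihydroxy-2,6,6-trimethylcyclohexyl]-3-methylpenta-2,4-dien-1-ol | OC/C=C(C)/C=C/[C@H]1C(C)(C)C[C@H](O)C[C@]1(C)O | intermediate
10 | [(2E,4E)-5-[(1S,2S,4S)-2,4-dihydroxy-2,6,6-trimethylcyclohexyl]-3-methylpenta-2,4-dien-1-yl]triphenylphosphonium bromide | [Br-].c1ccccc1[P+](c1ccccc1)(c1ccccc1)C/C=C(C)/C=C/[C@H]1C(C)(C)C[C@H](O)C[C@]1(C)O | intermediate
11 | ethyl (2E,4E)-5-[(1S,2S,5R,6R)-5-hydroxy-1,3,3-trimethyl-7-oxabicyclo[4.1.0]heptan-2-yl]-3-methylpenta-2,4-dienoate | CCOC(=O)/C=C(C)/C=C/[C@H]1C(C)(C)C[C@@H](O)[C@H]2O[C@@]12C | intermediate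
12 | (2E,4E)-5-[(1S,2R,4R)-2,4-dihydroxy-2,6,6-trimethylcyclohexyl]-3-methylpenta-2,4-dien-1-ol | OC/C=C(C)/C=C/[C@H]1C(C)(C)C[C@@H](O)C[C@@]1(C)O | intermediate
13 | [(2E,4E)-5-[(1S,2R,4R)-2,4-dihydroxy-2,6,6-trimethylcyclohexyl]-3-methylpenta-2,4-dien-1-yl]triphenylphosphonium bromide | [Br-].c1ccccc1[P+](c1ccccc1)(c1ccccc1)C/C=C(C)/C=C/[C@H]1C(C)(C)C[C@@H](O)C[C@@]1(C)O | intermediate
14 | (2E,4E,6E)-2,7-dimethylocta-2,4,6-trienedial | O=C/C(C)=C/C=C/C=C(C)/C=O | starting material
15 | ring A ylide, [(2E,4E)-5-[(1S,2S,4S)-2,4-dihydroxy-2,6,6-trimethylcyclohexyl]-3-methylpenta-2,4-dien-1-ylidene]triphenylphosphorane | c1ccccc1P(c1ccccc1)(c1ccccc1)=C/C=C(C)/C=C/[C@H]1C(C)(C)C[C@H](O)C[C@]1(C)O | intermediate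
16 | (2E,4E,6E,8Z,10E,12E)-13-[(1S,2S,4S)-2,4-dihydroxy-2,6,6-trimethylcyclohexyl]-2,7,11-trimethyltrideca-2,4,6,8,10,12-hexaenal | O=C/C(C)=C/C=C/C=C(C)/C=C\C=C(C)\C=C\[C@H]1C(C)(C)C[C@H](O)C[C@]1(C)O | intermediate
17 | (2E,4E,6E,8E,10E,12E)-13-[(1S,2S,4S)-2,4-dihydroxy-2,6,6-trimethylcyclohexyl]-2,7,11-trimethyltrideca-2,4,6,8,10,12-hexaenal | O=C/C(C)=C/C=C/C=C(C)/C=C/C=C(C)/C=C/[C@H]1C(C)(C)C[C@H](O)C[C@]1(C)O | intermediate
18 | ring B ylide, [(2E,4E)-5-[(1S,2R,4R)-2,4-dihydroxy-2,6,6-trimethylcyclohexyl]-3-methylpenta-2,4-dien-1-ylidene]triphenylphosphorane | c1ccccc1P(c1ccccc1)(c1ccccc1)=C/C=C(C)/C=C/[C@H]1C(C)(C)C[C@@H](O)C[C@@]1(C)O | intermediate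
19 | 11'Z isomer of (3S,5S,6S,3'R,5'R,6'S)-5,6,5',6'-tetrahydro-β,β-carotene-3,5,3',5'-tetrol | CC(/C=C/C=C(C)/C=C/[C@H]1C(C)(C)C[C@H](O)C[C@]1(C)O)=C\C=C\C=C(C)\C=C/C=C(C)/C=C/[C@H]1C(C)(C)C[C@@H](O)C[C@@]1(C)O | intermediate
20 | all-E (3S,5S,6S,3'R,5'R,6'S)-5,6,5',6'-tetrahydro-β,β-carotene-3,5,3',5'-tetrol | CC(/C=C/C=C(C)/C=C/[C@H]1C(C)(C)C[C@H](O)C[C@]1(C)O)=C\C=C\C=C(C)\C=C\C=C(C)\C=C\[C@H]1C(C)(C)C[C@@H](O)C[C@@]1(C)O | intermediate
21 | all-E (5S,6S,5'R,6'S)-5,5'-dihydroxy-5,6,5',6'-tetrahydro-β,β-carotene-3,3'-dione | CC(/C=C/C=C(C)/C=C/[C@H]1C(C)(C)CC(=O)C[C@]1(C)O)=C\C=C\C=C(C)\C=C\C=C(C)\C=C\[C@H]1C(C)(C)CC(=O)C[C@@]1(C)O | target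

## Step count

Total step count: 12. Longest linear sequence: 9 steps (1, 2, 3, 4, 5, 6, 10, 11, 12).

## Three steps most likely to fail

**Step 12 (double oxidation beside a nonaene).** The polyene may not survive an oxidant, or the fresh β-hydroxy ketones may dehydrate. In that case the ketones are put in before any polyene exists. The fallback sets out from salts 10 and 13. Parikh–Doering oxidation (SO3·pyridine, DMSO, i-Pr2NEt, 0 °C) of their only oxidisable hydroxyl gives the ring A keto phosphonium bromide F1 and the ring B keto phosphonium bromide F2. F1 and excess 14 under base-free Wittig conditions (1,2-epoxybutane, EtOH, reflux, then thermal Z to E equilibration) give the C25 keto aldehyde F3. F3 and F2 under the same conditions give 21 directly, so the fallback comes back to the route at 21.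

**Step 10 (statistical mono-olefination of the dialdehyde).** If double condensation or inseparable mixtures dominate, the C10 unit is desymmetrised before coupling. The fallback sets out from 14. Trimethyl orthoformate in MeOH with catalytic p-TsOH, stopped at partial conversion with recycling of 14, gives the C10 mono(dimethyl acetal) F4. Wittig reaction of salt 10 (through ylide 15; NaOMe, MeOH/CH2Cl2) with F4 gives the C25 dimethyl acetal F5. Brief treatment with dilute aqueous oxalic acid in acetone releases the aldehyde, and the fallback comes back to the route at 17.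

**Step 7 (epoxidation on the face that already carries the side chain).** The directed epoxidation of 7 may be slow or unselective.

## Further compounds

F1 | step 12 | [(2E,4E)-5-[(1S,2S)-2-hydroxy-2,6,6-trimethyl-4-oxocyclohexyl]-3-methylpenta-2,4-dien-1-yl]triphenylphosphonium bromide | [Br-].c1ccccc1[P+](c1ccccc1)(c1ccccc1)C/C=C(C)/C=C/[C@H]1C(C)(C)CC(=O)C[C@]1(C)O
F2 | step 12 | [(2E,4E)-5-[(1S,2R)-2-hydroxy-2,6,6-trimethyl-4-oxocyclohexyl]-3-methylpenta-2,4-dien-1-yl]triphenylphosphonium bromide | [Br-].c1ccccc1[P+](c1ccccc1)(c1ccccc1)C/C=C(C)/C=C/[C@H]1C(C)(C)CC(=O)C[C@@]1(C)O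
F3 | step 12 | (2E,4E,6E,8E,10E,12E)-13-[(1S,2S)-2-hydroxy-2,6,6-trimethyl-4-oxocyclohexyl]-2,7,11-trimethyltrideca-2,4,6,8,10,12-hexaenal | O=C/C(C)=C/C=C/C=C(C)/C=C/C=C(C)/C=C/[C@H]1C(C)(C)CC(=O)C[C@]1(C)O
F4 | step 10 | (2E,4E,6E)-8,8-dimethoxy-2,7-dimethylocta-2,4,6-trienal | O=C/C(C)=C/C=C/C=C(C)/C(OC)OC
F5 | step 10 | dimethyl acetal of 17, (1S,3S,6S)-6-[(1E,3E,5E,7E,9E,11E)-13,13-dimethoxy-3,7,12-trimethyltrideca-1,3,5,7,9,11-hexaen-1-yl]-1,5,5-trimethylcyclohexane-1,3-diol | COC(OC)/C(C)=C/C=C/C=C(C)/C=C/C=C(C)/C=C/[C@H]1C(C)(C)C[C@H](O)C[C@]1(C)O
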